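The constants belong to no real substance; the result is computed.

At early times the gas crosses into solution far faster than the solid substrate dissolves, so although none is dissolved at the start, you may reckon with [dissolved gas] at 14 mM.

solid substrate 0.25 M; gas phase 14 mM (held); protic impurity 0.0750 M; time 1.5 h

    starting material → side product (k1 = 0.017 /s)
    target → over-reaction product (k2 = 6.0 × 10⁻⁴ /s)
    solid substrate ⇌ starting material, rate k3*(cs3 - [starting material]) while solid is left; crystals form when [starting material] > cs3 (cs3 = 0.20 M, k3 = 1.5 × 10⁻⁴ /s)
    gas phase ⇌ dissolved gas, rate k4*(csat - [dissolved gas]) (k4 = 0.10 /s, csat = 14 mM)
    starting material + protic impurity → quenched substrate (k5 = 0.0064 /M/s)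
    starting material + dissolved gas → target (k6 = 0.67 /M/s)

1. amount of target at 1.5 h, in percent of the solid substrate charged
2. the change that raises the amount of target at 1.5 h, in percent of the solid substrate charged most ("none" if none brings more than 2 percentage points) (winter / autumn / dusk / noon / none)
3. amount of target at 1.5 h, in percent of the solid substrate charged, after autumn

- winter: doubling the dissolution coefficient of step 3, all else as stated
- autumn: doubling the solubility in step 3, all else as stated
- dusk: doubling the saturation concentration of gas phase, all else as stated
- noon: doubling the transfer coefficient of step 4, all else as stated

- solid, in amounts per volume of the solution: solid substrate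
- at the start none of the gas is dissolved
- at the start none of the solid substrate is in solution
- run time (flask): 1.5 h

Here is my reckoning. Dissolution feeds the solution at 108 mM/h. [starting material] is consumed pseudo-first-order at 0.0269 /s, far faster than the solid dissolves, so it holds a low steady state. Of what dissolves, a share 34.9 % becomes target. Dissolution can deliver 64.8 % by the end, less than the charge, so solid lasts the run.

Target climbs towards 6.98 %, the target ceiling: the level, in percent of the charge, at which over-reaction destroys target as fast as it forms while solid remains. The run spans 3.24 target lifetimes, so I expect 6.71 %.

Winter and autumn raise the feed to 216 mM/h, but by my reckoning the solid is then gone by 1.16 h and target decays, giving 6.12 % after autumn. Dusk raises the share instead, so my choice is dusk.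

The forecast gave 6.6 %, lower than my figure, then dusk, and 6.3 % after autumn, higher than mine. Its grounds began: “Gas transfer is fast, so dissolved gas stays near saturation”.

The simulation gives 6.64 %, dusk with a gain of 3.2 percentage points, and 6.27 % after autumn.

In this flask at 1.50 h, starting material is made 1.00 times as fast as it is used, and the side reaction consumes it 1.8 times as fast as target formation does. Target reads 6.64 %, under the ceiling, with 35.6 % of the solid substrate standing. Now take the flask charged with 0.15 M of solid substrate: its ceiling is 11.6 %, its solid is gone by 1.39 h by hand, and decay after that gives 8.70 %. That flask reads 8.97 %.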